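The route disconnects the C4=C5 alkene of the 3,6-dihydro-1,2-dioxin ring, which lies between the two oxygen-bearing allylic carbons C3 (bonded to O2) and C6 (the methoxy/hexadecyl ketal carbon bonded to O1). Ring-closing metathesis of an acyclic dialkyl peroxide that carries one vinyl group on each of these carbons creates this alkene and the six-membered peroxide ring in a single operation, without touching the O–O bond or either oxygenated centre. The precursor is a mixed methyl peroxyketal joined from an (R)-allylic hydroperoxide, whose C3 configuration comes from an invertive displacement, and a vinyl ketone dimethyl ketal; C6 is settled at the end by separation and acid equilibration.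

Key step: step 9

Remark on the chemistry: the ketal exchange in step 8 is not expected to favour either configuration at the new ketal carbon, so it is assumed that 13, 14, 15, 16 and 17 are each accompanied by their epimer at that carbon (C6 of the ring), which is not numbered separately, should react in the same way, and is removed and recycled at the ester stage in step 12.

Step 1
Reactants: 1 3-[(tert-butyldimethylsilyl)oxy]propanal; 2 vinylmagnesium bromide
Product: 3 rac-5-[(tert-butyldimethylsilyl)oxy]pent-1-en-3-ol
Conditions: THF, −78 → 0 °C; sat. aq. NH4Cl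
Reagents that add atoms: none
Why: Grignard 1,2-addition of the vinyl nucleophile to the unhindered aldehyde should give the secondary allylic alcohol, whose new stereocentre forms without control (racemate) and is resolved in step 2.

Step 2
Reactants: 3 rac-5-[(tert-butyldimethylsilyl)oxy]pent-1-en-3-ol
Product: 4 (3S)-5-[(tert-butyldimethylsilyl)oxy]pent-1-en-3-ol
Conditions: Ti(OiPr)4 (0.2 equiv), D-(−)-diisopropyl tartrate (0.3 equiv), t-BuOOH (0.6 equiv), 4 Å MS, CH2Cl2, −20 °C
Reagents that add atoms: none
Why: Sharpless kinetic resolution: with the D-(−)-tartrate ligand the titanium tartrate catalyst should epoxidise the (R)-enantiomer much faster, so that the (S)-alcohol is recovered in high enantiomeric purity once conversion has passed one half and is separated from the more polar epoxy alcohol.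

Step 3
Reactants: 4 (3S)-5-[(tert-butyldimethylsilyl)oxy]pent-1-en-3-ol
Product: 5 (3S)-5-[(tert-butyldimethylsilyl)oxy]pent-1-en-3-yl methanesulfonate
Conditions: MsCl, Et3N, CH2Cl2, −30 °C; cold aqueous work-up, used at once
Reagents that add atoms: methanesulfonyl chloride, CS(=O)(=O)Cl
Why: O-Sulfonylation (mesylation) of the alcohol does not touch the C3–O bond, so the S configuration is retained, and the reactive allylic mesylate is kept cold and used directly to forestall ionisation.

Step 4
Reactants: 5 (3S)-5-[(tert-butyldimethylsilyl)oxy]pent-1-en-3-yl methanesulfonate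
Product: 6 tert-butyl{[(3R)-3-hydroperoxypent-4-en-1-yl]oxy}dimethylsilane
Conditions: 50% aq. H2O2 (large excess), KOH, MeOH/THF, 0 °C → rt
Reagents that add atoms: hydrogen peroxide, OO
Why: SN2 displacement of the sulfonate by the hydroperoxide anion, a small α-effect nucleophile used in large excess, should give the secondary hydroperoxide with inversion at C3 (S to R), following the established perhydrolysis of secondary alkyl methanesulfonates, while the silyl ether tolerates the cold alkaline medium.

Step 5
Reactants: 7 heptadecanoyl chloride; 8 trimethylsilylacetylene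
Product: 9 1-(trimethylsilyl)nonadec-1-yn-3-one
Conditions: PdCl2(PPh3)2 (2 mol %), CuI (4 mol %), Et3N, THF, rt
Reagents that add atoms: none
Why: Acyl Sonogashira coupling (oxidative addition of the acid chloride to zerovalent palladium, transmetallation from the copper acetylide, reductive elimination) should give the silyl ynone without over-addition to the ketone.

Step 6
Reactants: 9 1-(trimethylsilyl)nonadec-1-yn-3-one
Product: 11 3,3-dimethoxynonadec-1-yne, via silyl alkynyl ketal 10 (not isolated)
Conditions: HC(OMe)3, MeOH/CH2Cl2, TsOH·H2O (cat.), rt; then K2CO3, rt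
Reagents that add atoms: trimethyl orthoformate, COC(OC)OC; methanol, CO
Why: Acid-catalysed ketalisation with the orthoformate as water scavenger (the silyl group shields the alkyne terminus against conjugate addition of methanol) is followed, once the acid is neutralised, by carbonate-mediated methanolysis of the alkynyl C–Si bond in the same flask.

Step 7
Reactants: 11 3,3-dimethoxynonadec-1-yne
Product: 12 3,3-dimethoxynonadec-1-ene
Conditions: H2 (1 atm), Pd/CaCO3 poisoned with Pb(OAc)2 (Lindlar catalyst), quinoline, hexane, rt
Reagents that add atoms: none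
Why: Lindlar semihydrogenation of the terminal alkyne should stop at the vinyl group, this detour through the alkyne being taken because a vinyl ketone cannot be ketalised directly without conjugate addition of methanol.

Step 8
Reactants: 6 tert-butyl{[(3R)-3-hydroperoxypent-4-en-1-yl]oxy}dimethylsilane; 12 3,3-dimethoxynonadec-1-ene (excess)
Product: 13 tert-butyl{[(3R)-3-{[(3S)-3-methoxynonadec-1-en-3-yl]peroxy}pent-4-en-1-yl]oxy}dimethylsilane
Conditions: pyridinium p-toluenesulfonate (PPTS, 10 mol %), 5 Å MS, CH2Cl2, 0 °C; chromatography on Et3N-deactivated silica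
Reagents that add atoms: none
Why: Acid-catalysed transketalisation: loss of methanol from 12 gives a methoxy-stabilised cation that the terminal oxygen of the hydroperoxide captures at the ketal carbon while the sieves take up methanol, C3 is not involved, and the new ketal stereocentre forms without control, so that 13 is expected together with its epimer at that carbon.

Step 9
Reactants: 13 tert-butyl{[(3R)-3-{[(3S)-3-methoxynonadec-1-en-3-yl]peroxy}pent-4-en-1-yl]oxy}dimethylsilane (with its ketal epimer)
Product: 14 tert-butyl{2-[(3R,6S)-6-hexadecyl-6-methoxy-3,6-dihydro-1,2-dioxin-3-yl]ethoxy}dimethylsilane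
Conditions: RuCl2(=CHPh)(PCy3)(H2IMes) (second-generation Grubbs catalyst, 5 mol %), CH2Cl2 (5 mM), 40 °C, argon sparge
Reagents that add atoms: none
Why: The ruthenium benzylidene should first exchange with the more accessible vinyl group on C3, and the resulting alkylidene then engages the vinyl group on the fully substituted C6 in an intramolecular [2+2] cycloaddition, the metallacyclobutane collapsing to the C4=C5 bond with release of ethylene (Chauvin mechanism). The closest known reaction types are ring-closing metathesis of diallyl ethers to 3,6-dihydro-2H-pyrans and ruthenium-catalysed metathesis of alkenyl dialkyl peroxides, in which the O–O bond survives. The six-membered 3,6-dihydro-1,2-dioxin ring closes by union of the two terminal alkene carbons of one chain, and a ring of this size can hold only a Z alkene. No stereocentre is created and no bond to C3 or C6 is broken, so both configurations pass through unchanged. The step needs chemoselectivity for the alkenes over the peroxide and cyclisation over oligomerisation; the substrate has no hydroperoxide O–H, the quaternary C6 and the gauche C–O–O–C tether hold the two vinyl groups close, and high dilution with removal of ethylene favours ring closure. The ketal epimer that accompanies 13 should cyclise in the same way.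

Step 10
Reactants: 14 tert-butyl{2-[(3R,6S)-6-hexadecyl-6-methoxy-3,6-dihydro-1,2-dioxin-3-yl]ethoxy}dimethylsilane (with its C6 epimer)
Product: 15 2-[(3R,6S)-6-hexadecyl-6-methoxy-3,6-dihydro-1,2-dioxin-3-yl]ethan-1-ol
Conditions: HF·pyridine, pyridine, THF, 0 °C → rt
Reagents that add atoms: none
Why: Fluoride cleaves the primary Si–O bond in a pyridine-buffered medium that should be neither basic enough to trigger Kornblum–DeLaMare opening of the dioxene nor acidic enough to ionise the ketal, and the accompanying C6 epimer reacts alike.

Step 11
Reactants: 15 2-[(3R,6S)-6-hexadecyl-6-methoxy-3,6-dihydro-1,2-dioxin-3-yl]ethan-1-ol (with its C6 epimer)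
Product: 17 [(3R,6S)-6-hexadecyl-6-methoxy-3,6-dihydro-1,2-dioxin-3-yl]acetic acid, via aldehyde 16 (not isolated)
Conditions: TEMPO (0.2 equiv), PhI(OAc)2 (2.5 equiv), CH2Cl2/H2O (2:1), 0 °C → rt; used without storage
Reagents that add atoms: water, O
Why: Oxoammonium-mediated (TEMPO) oxidation takes the primary alcohol to the aldehyde and, through its hydrate, to the carboxylic acid under base-free conditions that should spare the peroxide, the ring alkene and the base-labile β-peroxy carbonyl unit, the C6 epimer being oxidised alike.

Step 12
Reactants: 17 [(3R,6S)-6-hexadecyl-6-methoxy-3,6-dihydro-1,2-dioxin-3-yl]acetic acid (with its C6 epimer)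
Product: 18 methyl [(3R,6S)-6-hexadecyl-6-methoxy-3,6-dihydro-1,2-dioxin-3-yl]acetate (chondrillin)
Conditions: Me3SiCHN2, MeOH/toluene, 0 °C; chromatography on silica gel (HPLC if needed) to remove the C6 epimer, which is re-equilibrated with PPTS (0.2 equiv) in MeOH/CH2Cl2 at rt and chromatographed again
Reagents that add atoms: (trimethylsilyl)diazomethane, C[Si](C)(C)C=[N+]=[N-]; methanol, CO
Why: Esterification by diazomethane, released in the flask by methanolysis of the silyl diazoalkane, is neutral and fast, so the β-peroxy ester should form without elimination, after which the two C6 epimers (cis and trans 3,6-disubstituted dioxenes) are parted by chromatography and the unwanted one is returned to an epimer mixture by reversible acid-catalysed ionisation of the ketal at C6 in methanol, which fixes C6 as S without involving C3.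

Compound list
1 | 3-[(tert-butyldimethylsilyl)oxy]propanal | O=CCCO[Si](C)(C)C(C)(C)C | starting material
2 | vinylmagnesium bromide | C=C[Mg]Br | starting material
3 | rac-5-[(tert-butyldimethylsilyl)oxy]pent-1-en-3-ol | OC(CCO[Si](C)(C)C(C)(C)C)C=C | intermediate
4 | (3S)-5-[(tert-butyldimethylsilyl)oxy]pent-1-en-3-ol | O[C@@H](CCO[Si](C)(C)C(C)(C)C)C=C | intermediate
5 | (3S)-5-[(tert-butyldimethylsilyl)oxy]pent-1-en-3-yl methanesulfonate | CS(=O)(=O)O[C@@H](CCO[Si](C)(C)C(C)(C)C)C=C | intermediate
6 | tert-butyl{[(3R)-3-hydroperoxypent-4-en-1-yl]oxy}dimethylsilane | OO[C@H](CCO[Si](C)(C)C(C)(C)C)C=C | intermediate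
7 | heptadecanoyl chloride | CCCCCCCCCCCCCCCCC(=O)Cl | starting material
8 | trimethylsilylacetylene | C[Si](C)(C)C#C | starting material
9 | 1-(trimethylsilyl)nonadec-1-yn-3-one | CCCCCCCCCCCCCCCCC(=O)C#C[Si](C)(C)C | intermediate
10 | (3,3-dimethoxynonadec-1-yn-1-yl)trimethylsilane | CCCCCCCCCCCCCCCCC(OC)(OC)C#C[Si](C)(C)C | intermediate (not isolated)
11 | 3,3-dimethoxynonadec-1-yne | CCCCCCCCCCCCCCCCC(OC)(OC)C#C | intermediate
12 | 3,3-dimethoxynonadec-1-ene | CCCCCCCCCCCCCCCCC(OC)(OC)C=C | intermediate
13 | tert-butyl{[(3R)-3-{[(3S)-3-methoxynonadec-1-en-3-yl]peroxy}pent-4-en-1-yl]oxy}dimethylsilane | CCCCCCCCCCCCCCCC[C@@](OO[C@H](CCO[Si](C)(C)C(C)(C)C)C=C)(OC)C=C | intermediate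
14 | tert-butyl{2-[(3R,6S)-6-hexadecyl-6-methoxy-3,6-dihydro-1,2-dioxin-3-yl]ethoxy}dimethylsilane | CCCCCCCCCCCCCCCC[C@@]1(OC)C=C[C@@H](CCO[Si](C)(C)C(C)(C)C)OO1 | intermediate
15 | 2-[(3R,6S)-6-hexadecyl-6-methoxy-3,6-dihydro-1,2-dioxin-3-yl]ethan-1-ol | CCCCCCCCCCCCCCCC[C@@]1(OC)C=C[C@@H](CCO)OO1 | intermediate
16 | [(3R,6S)-6-hexadecyl-6-methoxy-3,6-dihydro-1,2-dioxin-3-yl]acetaldehyde | CCCCCCCCCCCCCCCC[C@@]1(OC)C=C[C@@H](CC=O)OO1 | intermediate (not isolated)
17 | [(3R,6S)-6-hexadecyl-6-methoxy-3,6-dihydro-1,2-dioxin-3-yl]acetic acid | CCCCCCCCCCCCCCCC[C@@]1(OC)C=C[C@@H](CC(=O)O)OO1 | intermediate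
18 | methyl [(3R,6S)-6-hexadecyl-6-methoxy-3,6-dihydro-1,2-dioxin-3-yl]acetate (chondrillin) | CCCCCCCCCCCCCCCC[C@@]1(OC)C=C[C@@H](CC(=O)OC)OO1 | target

Total step count: 12.
Longest linear sequence: 9 steps (steps 1–4 and 8–12); the ketal branch (steps 5–7) joins at step 8.

Steps most likely to fail

1. Step 9 (ring-closing metathesis). The alkylidene formed at the C3 vinyl group may be consumed by electron transfer to, or fragmentation at, the neighbouring allylic O–O bond. Released PCy3 may deoxygenate the peroxide. The alkylidene may also engage a second molecule faster than the hindered vinyl group on C6, giving oligomers. The fallback sets out from 6 and comes back at 14 (with its C6 epimer); it forms C4=C5 by carbonyl olefination and closes the ring at O1–C6, so that no metal alkylidene meets the peroxide. Hydroperoxide 6 is capped with 2-methoxypropene (PPTS, CH2Cl2, 0 °C) to give the perketal tert-butyl{[(3R)-3-[(2-methoxypropan-2-yl)peroxy]pent-4-en-1-yl]oxy}dimethylsilane F1. Ozonolysis (O3, CH2Cl2, −78 °C; PPh3) should give the α-peroxy aldehyde (2R)-4-[(tert-butyldimethylsilyl)oxy]-2-[(2-methoxypropan-2-yl)peroxy]butanal F2. Wittig reaction with the stabilised ylide 1-(triphenyl-λ5-phosphanylidene)octadecan-2-one F3 (from 7 and two equivalents of Ph3P=CH2) should give the enone (3R,4E)-1-[(tert-butyldimethylsilyl)oxy]-3-[(2-methoxypropan-2-yl)peroxy]docos-4-en-6-one F4. Brief treatment with aqueous acetic acid in THF frees the hydroperoxide (3R,4E)-1-[(tert-butyldimethylsilyl)oxy]-3-hydroperoxydocos-4-en-6-one F5. Irradiation at 350 nm through Pyrex isomerises it to (3R,4Z)-1-[(tert-butyldimethylsilyl)oxy]-3-hydroperoxydocos-4-en-6-one F6, which is trapped as it forms as the cyclic peroxyhemiketal (6R)-6-{2-[(tert-butyldimethylsilyl)oxy]ethyl}-3-hexadecyl-3,6-dihydro-1,2-dioxin-3-ol F7. Short exposure to PPTS and HC(OMe)3 in methanol then converts F7 into 14 and its C6 epimer.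

2. Step 4 (hydroperoxide displacement). The hydroperoxide anion may attack the terminal alkene carbon (SN2′). Base may eliminate methanesulfonic acid to give the diene. The allylic sulfonate may ionise in the protic medium, with loss of regiochemical and configurational integrity at C3. The fallback sets out from 5 and 12 and comes back at 13 (with its ketal epimer), bypassing 6 and step 8; the C3–O bond is made by alkylating a preformed peroxyketal hydroperoxide in an aprotic solvent without hydroxide or methanol. Ketal 12 is treated briefly with ethereal H2O2 and a trace of PPTS to exchange one methoxy group, giving 3-hydroperoxy-3-methoxynonadec-1-ene F8. Its caesium salt (CsOH·H2O, DMF, 0 °C) is then alkylated by mesylate 5 with inversion at C3, the known O-alkylation of α-alkoxy hydroperoxides by sulfonates.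

3. Step 8 (peroxyketal exchange). The exchange may stall at an equilibrium in which released methanol, rather than the hydroperoxide, recaptures the oxocarbenium ion. Prolonged acid exposure may divert this allyl-type cation to capture at its terminal carbon or to hydrolysis, or may degrade the allylic hydroperoxide. The fallback sets out from 12 and 6 and comes back at 13 (with its ketal epimer); the peroxyketal is formed by irreversible addition of the hydroperoxide to an enol ether, which liberates no methanol and needs only brief contact with acid. Ketal 12 loses methanol on treatment with Me3SiOTf and iPr2NEt (CH2Cl2, −20 °C → rt) to give the dienyl ether 3-methoxynonadeca-1,3-diene F9 as an E/Z mixture. In the presence of 6, F9 is protonated at C4 by PPTS (2 mol %, CH2Cl2, −20 °C) and captured at C3 by the hydroperoxide, the standard perketal synthesis from hydroperoxides and 2-alkoxyalkenes.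

Further compounds
F1 | step 9 | tert-butyl{[(3R)-3-[(2-methoxypropan-2-yl)peroxy]pent-4-en-1-yl]oxy}dimethylsilane | COC(C)(C)OO[C@H](CCO[Si](C)(C)C(C)(C)C)C=C
F2 | step 9 | (2R)-4-[(tert-butyldimethylsilyl)oxy]-2-[(2-methoxypropan-2-yl)peroxy]butanal | COC(C)(C)OO[C@H](CCO[Si](C)(C)C(C)(C)C)C=O
F3 | step 9 | 1-(triphenyl-λ5-phosphanylidene)octadecan-2-one | CCCCCCCCCCCCCCCCC(=O)C=P(c1ccccc1)(c1ccccc1)c1ccccc1
F4 | step 9 | (3R,4E)-1-[(tert-butyldimethylsilyl)oxy]-3-[(2-methoxypropan-2-yl)peroxy]docos-4-en-6-one | COC(C)(C)OO[C@H](CCO[Si](C)(C)C(C)(C)C)/C=C/C(=O)CCCCCCCCCCCCCCCC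
F5 | step 9 | (3R,4E)-1-[(tert-butyldimethylsilyl)oxy]-3-hydroperoxydocos-4-en-6-one | OO[C@H](CCO[Si](C)(C)C(C)(C)C)/C=C/C(=O)CCCCCCCCCCCCCCCC
F6 | step 9 | (3R,4Z)-1-[(tert-butyldimethylsilyl)oxy]-3-hydroperoxydocos-4-en-6-one | OO[C@H](CCO[Si](C)(C)C(C)(C)C)/C=C\C(=O)CCCCCCCCCCCCCCCC
F7 | step 9 | (6R)-6-{2-[(tert-butyldimethylsilyl)oxy]ethyl}-3-hexadecyl-3,6-dihydro-1,2-dioxin-3-ol (both C3 anomers) | CCCCCCCCCCCCCCCCC1(O)C=C[C@@H](CCO[Si](C)(C)C(C)(C)C)OO1
F8 | step 4 | 3-hydroperoxy-3-methoxynonadec-1-ene (racemic) | CCCCCCCCCCCCCCCCC(OC)(OO)C=C
F9 | step 8 | 3-methoxynonadeca-1,3-diene (E/Z mixture) | CCCCCCCCCCCCCCCC=C(OC)C=C
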